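- Of the substrate gone at the last violet reading, 67.8 % stands as target, and this share is the reading you build on.

the same everywhere: substrate 0.10 M
- blue: reagent 0.13 M; temperature 5 °C; run made earlier
- violet: reagent 0.30 M; temperature 27 °C; run made earlier
- gamma: reagent 0.200 M; temperature −5 °C; time 20 min
- epsilon: reagent 0.200 M; temperature 35 °C; time 20 min
- zeta: reagent 0.200 M; temperature 15 °C; time 20 min

| run | time / min | target / % | substrate / % |
|---|---|---|---|
| blue | 0.667 | 4.1 | 94.6 |
| blue | 1.00 | 6.6 | 91.8 |
| blue | 1.50 | 9.5 | 88.3 |
| blue | 2.50 | 14.2 | 83.1 |
| blue | 5.00 | 24.0 | 67.6 |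
| blue | 8.00 | 34.1 | 60.7 |
| violet | 0.200 | 15.3 | 75.2 |
| violet | 0.333 | 24.0 | 62.5 |
| violet | 0.500 | 33.2 | 53.3 |
| violet | 0.833 | 41.6 | 36.4 |
| violet | 1.50 | 53.2 | 20.4 |
| violet | 2.50 | 60.1 | 11.4 |

(readings scatter by 1 percentage point)

- candidate steps: substrate + reagent -> target; substrate + 2 reagent -> side product; reagent + target -> over-reaction product; substrate -> decomposition product

* the flask with the highest amount of target, in percent of the substrate charged ("all alike" if they lie within 1.5 percentage points) (gamma / epsilon / zeta / all alike)
* final target, as a percentage of the substrate charged, in gamma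
* final target, as a percentage of the substrate charged, in epsilon
* final target, as a percentage of the substrate charged, in zeta

- The candidate steps are: substrate + reagent to target, substrate + two reagent to side product, reagent + target to over-reaction product, and substrate alone to decomposition product.
- Turn reagent first. Mean [reagent] in violet was about 0.241 M, so s reads 1.96 L mol⁻¹: this is the selectivity factor, side-product rate over target rate per unit [reagent].
- The side share of consumed substrate is s[reagent]/(1 + s[reagent]). At the charge that gives 28.2 %, but [reagent] falls, and its mean in a finishing flask is about 0.136 M. So I reckon a side share of 21.1 % and a target ceiling of 78.9 %, holding s fixed across temperature.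
- Turn temperature next, in powers of ten. Blue lost 0.217 powers of ten of substrate in 8.00 min, and violet lost 0.943 in 2.50 min.
- With blue's mean [reagent] near 0.104 M, violet runs 6.00 times as fast per unit [reagent], faster than blue.
- Interpolated on the logarithm, 20 min gives gamma 0.314 powers of ten, zeta 1.60 and epsilon 8.15.
- Turn time last. I take no rate for over-reaction from the readings, so my estimates count none of it: 40.6 % in gamma, 76.9 % in zeta and 78.9 % in epsilon.
- The forecast names zeta, with 40 % in gamma, 69 % in epsilon and 74 % in zeta, warning for epsilon that “unseen over-reaction or decomposition may cost more”.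
- The flasks give zeta the most target: 39.7 % in gamma, 61.8 % in epsilon, 7.2 percentage points below the forecast, and 70.2 % in zeta.

    substrate + reagent → target (k = 0.0999 L mol⁻¹ s⁻¹, Ea = 58.0 kJ mol⁻¹)
    substrate + 2 reagent → side product (k = 0.183 L² mol⁻² s⁻¹, Ea = 49.0 kJ mol⁻¹)
    reagent + target → over-reaction product (k = 0.00307 L mol⁻¹ s⁻¹, Ea = 76.0 kJ mol⁻¹)
    substrate → decomposition product (k = 2.76 × 10⁻⁵ s⁻¹, Ea = 100 kJ mol⁻¹)
    (constants at 35 °C)

- Epsilon holds 19.9 % side product against the reckoned 21.1 %, while its target and over-reaction product together make 79.9 %. The neighbouring flask is epsilon charged with 0.025 M of substrate, which is 8.00 equiv of reagent. With the same s, its mean [reagent] is about 0.184 M and its side share 26.5 %. That flask holds 25.2 % side product, 41.6 % target and 33.1 % over-reaction product.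

(The earlier runs and the new flask were computed on assumed constants, and the scatter is random.)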